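The earlier runs and the new flask are simulated with made-up constants; the scatter is artificial.

Slowness is what the spring run shows first: between 2.00 h and 2.50 h complex with two exchanged gains 1.7 percentage points. Its last reading is 22.7%, good to 0.5 points. The step before, from 1.33 h to 2.00 h, gained 4.1 points, so the curve reads as flattening, and we ask what the charges allow.

| flask | starting complex | incoming ligand | leaving ligand | remark | time |
|---|---|---|---|---|---|
| spring | 0.050 M | 0.0525 M | 0.15 M | run made earlier |  |
| flask | 0.050 M | 0.0525 M | 0.100 M |  | 25 h |

spring run (percent of the starting complex charged)

| time / h | complex with two exchanged / % |
|---|---|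
| 0.167 | 0.9 |
| 0.500 | 6.2 |
| 0.833 | 11.7 |
| 1.33 | 16.9 |
| 2.00 | 21.0 |
| 2.50 | 22.7 |

(readings scatter by 0.5 percentage points)

1. time up to 25 h at which complex with two exchanged stands highest
2. the amount of complex with two exchanged, in percent of the starting complex charged, at that time
3. the first time at which complex with two exchanged reaches 22%, in the same percent

We build the flask up one process at a time. First come the main steps. Each exchange takes one incoming ligand, so two exchanges on every starting complex take two, and incoming ligand is the limiting reagent of this count:

f = 0.0525 M / (2 × 0.050 M) = 52.5%

We call f the ligand fill, the share of the two places on each starting complex that the charged incoming ligand can take. It is the ceiling for complex with two exchanged, reached when each ligand goes to finish a complex.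

Next we add chance. In the statistical case, our zero, ligand lands at random on the places, and a complex holds two with chance:

f × f = 27.6%

Then comes leaving ligand. The last spring reading lies below that zero with 0.15 M charged, and it is still rising. The flask has 0.100 M, and no earlier run varies that charge, so its effect is a guess. We commit to the zero as our peak height.

The forecast sits lower than our number: 26% at 25 h, with the asked level reached at 2.2 h. Of the curve it says “I see no sign of decline”.

In the flask, complex with two exchanged stands highest at 7.60 h, with 30.9%, and reaches the asked level at 1.93 h.

    starting complex + incoming ligand ⇌ leaving ligand + complex with one exchanged (K = 3.80, k = 0.230 M⁻¹ min⁻¹)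
    leaving ligand → by-product carried off (k = 0.00810 min⁻¹)
    complex with one exchanged + incoming ligand ⇌ leaving ligand + complex with two exchanged (K = 25.0, k = 0.560 M⁻¹ min⁻¹)
    complex with two exchanged + incoming ligand ⇌ leaving ligand + complex with three exchanged (K = 0.250, k = 0.160 M⁻¹ min⁻¹)
    complex with one exchanged → decomposed reagent (k = 5.30 × 10⁻⁴ min⁻¹)
    leaving ligand + starting complex → side product (k = 0.110 M⁻¹ min⁻¹)

That peak lies 3.3 points above our zero and below the ceiling, and it comes earlier than forecast. At that time, 7.60 h, complex with three exchanged stands at 7.10%. By 25.0 h complex with two exchanged in the flask is down to 27.8%, while complex with three exchanged has grown to 14.2%. The neighbouring flask charges 0.12 M of starting complex with the same incoming ligand, so its fill is 21.9% and its zero 4.79%. Its highest amount stands above that zero and below that ceiling, at 15.0%.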